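The benzene ring is cut at C2–C3. Its meta oxygens on C1 and C5, the C4 methoxy group and the C3 chain form the pattern of a folded 1,3,5-triketone. That triketone can be stored as the ring of 2-heptadecyl-3-methoxy-6-methyl-4H-pyran-4-one. In this pyranone, C2 to C6 are already arene carbons C3, C4, C5, C6 and C1, and the 6-methyl group is the future C2. Hot Ba(OH)2 in aqueous dioxane should open this heterocycle and reclose it by aldol condensation. This exchanges the ring oxygen for carbon and delivers the fully substituted resorcinol in one operation. The pyranone comes from kojic acid and heptadecanal. Selective protection, methylation and deprotection finish the route.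

Key step: step 6

Remark: arene locants are those of the target (C1 carries the free hydroxyl, C3 the chain). The target is achiral; the one stereocentre made on the way (hydroxyalkylation product, racemic) is erased one step later. No extra activating or blocking group is put on the pyranone, because its own 3-methoxy group already biases the ring closure.

Step 1
Reactants: 1 kojic acid
Product: 2 chlorokojic acid, 2-(chloromethyl)-5-hydroxy-4H-pyran-4-one
Conditions: SOCl2 (neat), rt
Reagents that add atoms: thionyl chloride, O=S(Cl)Cl
Why: Deoxychlorination of the primary, allylic-type alcohol through its chlorosulfite is a standard reaction of kojic acid, and the acidic enolic 5-hydroxyl forms no stable chloride and is returned on work-up.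

Step 2
Reactants: 2 chlorokojic acid
Product: 3 allomaltol, 5-hydroxy-2-methyl-4H-pyran-4-one
Conditions: Zn dust, conc. HCl, H2O, 70 °C
Reagents that add atoms: none
Why: Dissolving-metal reductive dehalogenation cleaves the activated allylic C–Cl bond, while the vinylogous-ester carbonyl of the pyranone is not reduced under these conditions.

Step 3
Reactants: 3 allomaltol; 4 heptadecanal
Product: 5 racemic 3-hydroxy-2-(1-hydroxyheptadecyl)-6-methyl-4H-pyran-4-one
Conditions: NaOH (1.1 equiv), MeOH/THF/H2O, rt; then 1 M HCl
Reagents that add atoms: none
Why: In this aldol-type hydroxyalkylation the anion of the enolic hydroxypyranone reacts as a phenolate-like carbon nucleophile at C6, ortho to the oxido group, as it does with formaldehyde, acetaldehyde and propanal, the modest basicity of this salt keeps self-aldol of 4 slow and the cosolvents bring both partners into one phase; the carbinol centre forms without control (racemate) and is erased in step 4.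

Step 4
Reactants: 5 racemic 3-hydroxy-2-(1-hydroxyheptadecyl)-6-methyl-4H-pyran-4-one
Product: 6 2-heptadecyl-3-hydroxy-6-methyl-4H-pyran-4-one
Conditions: Zn dust, conc. HCl, AcOH, 70 °C
Reagents that add atoms: none
Why: Acid ionises the carbinol, which the neighbouring enolic hydroxyl activates in the manner of an ortho-hydroxybenzyl alcohol, and zinc reduces the cation (dissolving-metal deoxygenation, the reaction that turns 2-(1-hydroxyalkyl)-3-hydroxy-4-pyranones into their 2-alkyl homologues), while the ring carbonyl survives as in step 2 and the stereocentre disappears.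

Step 5
Reactants: 6 2-heptadecyl-3-hydroxy-6-methyl-4H-pyran-4-one
Product: 7 2-heptadecyl-3-methoxy-6-methyl-4H-pyran-4-one
Conditions: MeI, K2CO3, acetone, reflux
Reagents that add atoms: iodomethane, CI
Why: Williamson O-methylation of the acidic enolic hydroxyl (as for maltol) installs the future C4 methoxy group and, by removing the only ionisable proton, keeps the pyranone neutral and open to hydroxide addition in step 6.

Step 6
Reactants: 7 2-heptadecyl-3-methoxy-6-methyl-4H-pyran-4-one
Product: 9 5-heptadecyl-4-methoxybenzene-1,3-diol, via 5-methoxytricosane-2,4,6-trione 8 (not isolated)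
Conditions: Ba(OH)2·8H2O (4 equiv), degassed 1,4-dioxane/H2O (2:1), argon, reflux; then 2 M HCl, 0 °C
Reagents that add atoms: water (delivered as hydroxide), O
Why: Hydroxide adds to the less hindered α-carbon C6 of 7, the C6–O1 bond breaks and the ring unfolds to triketone 8, kept as its barium enolate; deprotonation of the terminal methyl group of 8 (C1, the old 6-methyl) lets this carbon add to the C6 ketone that carries the chain, and loss of water followed by enolisation of the two remaining carbonyl groups gives the benzene ring of 9 (new bond: arene C2–C3). The closest known reaction type is the alkali conversion of 2,6-dimethyl-4-pyranone by way of heptane-2,4,6-trione into orcinol, an intramolecular aldol condensation, of which this 3-methoxy, unsymmetrically dialkylated substrate is a new member. The one ring closes in the 6-(enolendo)-exo-trig mode, a favoured one, since both carbons of the C1=C2 enolate end up inside the new ring while the attacked C6=O bond points out of it. No stereocentre is formed, and the labile C5 centre of 8 becomes planar. The selectivity required is that C1, the methyl carbon, rather than C7, the first methylene of the chain, acts as the nucleophile: base first ionises the most acidic C3 methylene, which masks C2 and C4 as an enolate and leaves C6, made more electrophilic by the adjacent methoxy group, as the only free ketone, a carbon that C1 alone can reach through a six-membered transition state, and the methyl carbanion is also the less hindered one and leads to the less crowded arene. Chelation by divalent barium and the low level of free hydroxide from this sparingly soluble base should hold back retro-Claisen fragmentation, dioxane brings the waxy substrate into the reacting phase, and exclusion of air protects the electron-rich product.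

Step 7
Reactants: 9 5-heptadecyl-4-methoxybenzene-1,3-diol
Product: 10 3-heptadecyl-2-methoxy-5-(triisopropylsilyloxy)phenol
Conditions: TIPSCl (1.0 equiv), imidazole, CH2Cl2/DMF, 0 °C
Reagents that add atoms: triisopropylsilyl chloride, CC(C)[Si](Cl)(C(C)C)C(C)C
Why: Silyl ether formation under steric control should take the C1 hydroxyl first, because it has hydrogen on both sides whereas the C5 hydroxyl sits next to, and is hydrogen-bonded to, the out-of-plane C4 methoxy group.

Step 8
Reactants: 10 3-heptadecyl-2-methoxy-5-(triisopropylsilyloxy)phenol
Product: 11 (3-heptadecyl-4,5-dimethoxyphenoxy)triisopropylsilane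
Conditions: MeI, K2CO3, dry acetone, 45 °C
Reagents that add atoms: iodomethane, CI
Why: Williamson ether synthesis acts on the only free phenol, and the triisopropylsilyl ether tolerates anhydrous carbonate in acetone and cannot migrate within the molecule to a meta oxygen.

Step 9
Reactants: 11 (3-heptadecyl-4,5-dimethoxyphenoxy)triisopropylsilane
Product: 12 3-heptadecyl-4,5-dimethoxyphenol (target)
Conditions: Bu4NF, AcOH, THF, 0 °C
Reagents that add atoms: none
Why: Fluoride-induced desilylation, driven by the strong Si–F bond, frees the C1 phenol, the acetic acid buffer keeps the electron-rich phenoxide from standing in base, and the methyl ethers and the alkyl chain are inert.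

Compound list
1 | kojic acid, 5-hydroxy-2-(hydroxymethyl)-4H-pyran-4-one | OCc1cc(=O)c(O)co1 | starting material
2 | chlorokojic acid, 2-(chloromethyl)-5-hydroxy-4H-pyran-4-one | ClCc1cc(=O)c(O)co1 | intermediate
3 | allomaltol, 5-hydroxy-2-methyl-4H-pyran-4-one | Cc1cc(=O)c(O)co1 | intermediate
4 | heptadecanal | CCCCCCCCCCCCCCCCC=O | starting material
5 | racemic 3-hydroxy-2-(1-hydroxyheptadecyl)-6-methyl-4H-pyran-4-one | CCCCCCCCCCCCCCCCC(O)c1oc(C)cc(=O)c1O | intermediate
6 | 2-heptadecyl-3-hydroxy-6-methyl-4H-pyran-4-one | CCCCCCCCCCCCCCCCCc1oc(C)cc(=O)c1O | intermediate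
7 | 2-heptadecyl-3-methoxy-6-methyl-4H-pyran-4-one | CCCCCCCCCCCCCCCCCc1oc(C)cc(=O)c1OC | intermediate
8 | 5-methoxytricosane-2,4,6-trione (C5 configurationally labile) | CCCCCCCCCCCCCCCCCC(=O)C(OC)C(=O)CC(C)=O | intermediate (not isolated)
9 | 5-heptadecyl-4-methoxybenzene-1,3-diol | CCCCCCCCCCCCCCCCCc1cc(O)cc(O)c1OC | intermediate
10 | 3-heptadecyl-2-methoxy-5-(triisopropylsilyloxy)phenol | CCCCCCCCCCCCCCCCCc1cc(O[Si](C(C)C)(C(C)C)C(C)C)cc(O)c1OC | intermediate
11 | (3-heptadecyl-4,5-dimethoxyphenoxy)triisopropylsilane | CCCCCCCCCCCCCCCCCc1cc(O[Si](C(C)C)(C(C)C)C(C)C)cc(OC)c1OC | intermediate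
12 | 3-heptadecyl-4,5-dimethoxyphenol | CCCCCCCCCCCCCCCCCc1cc(O)cc(OC)c1OC | target

Total step count: 9. Longest linear sequence: 9 steps (1 to 12); 4 enters at step 3. Compound 3 is also a catalogue item, and buying it would bring both counts to 7.

Steps most likely to fail

Step 6.
- What may go wrong: hydroxide fragments the opened chain by retro-Claisen cleavage faster than the ring closes, or the closure starts in part from the chain methylene.
- Fallback (sets out from 4, comes back at 12): the arene is bought instead of built.
- Directed ortho-lithiation of 1,2-dimethoxybenzene (n-BuLi, TMEDA, Et2O, 0 °C to rt) gives (2,3-dimethoxyphenyl)lithium F1.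
- F1 adds to 4 to give racemic 1-(2,3-dimethoxyphenyl)heptadecan-1-ol F2.
- Ionic deoxygenation (Et3SiH, CF3CO2H, CH2Cl2, 0 °C) gives 1-heptadecyl-2,3-dimethoxybenzene F3.
- Sterically controlled C–H borylation ([Ir(OMe)(cod)]2, 4,4'-di-tert-butyl-2,2'-bipyridine, B2pin2, THF, 80 °C) takes the only ring hydrogen without an ortho neighbour. It gives 2-(3-heptadecyl-4,5-dimethoxyphenyl)-4,4,5,5-tetramethyl-1,3,2-dioxaborolane F4.
- Oxidation (H2O2, NaOH, THF/H2O, 0 °C) gives 12 directly, so that steps 7 to 9 are not needed.

Step 3.
- What may go wrong: self-condensation of the enolisable fatty aldehyde, poor contact between the ionic pyranone salt and the lipophilic aldehyde, or further condensation of the carbinol with a second pyranone.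
- Fallback (sets out from 3, comes back at 7): the ring–chain bond is made by cross-coupling instead of carbonyl addition.
- Electrophilic bromination of 3 ortho to the enolic hydroxyl (NBS, MeCN, 0 °C) gives 2-bromo-3-hydroxy-6-methyl-4H-pyran-4-one F5.
- O-methylation (MeI, K2CO3, acetone) gives 2-bromo-3-methoxy-6-methyl-4H-pyran-4-one F6.
- Heptadecylzinc bromide F7 is made from 1-bromoheptadecane, Zn dust and catalytic I2 in DMA at 80 °C.
- Negishi coupling of F6 and F7 under PdCl2(dppf) in THF at 50 °C gives 7.
- The coupling needs no base, so the vinylogous acyl bromide is not hydrolysed. The number of steps stays the same.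

Step 7.
- What may go wrong: insufficient discrimination between the two phenolic hydroxyls, with silylation at the wrong oxygen or at both.
- Fallback (sets out from 9, comes back at 11): the hydroxyl that is left for the later methylation is shifted from C5, which has one neighbour, to C4, which has two. Size alone then decides the silylation.
- Exhaustive methylation of 9 (excess MeI, K2CO3, DMF, rt) gives 1-heptadecyl-2,3,5-trimethoxybenzene F8.
- Oxidative demethylation of its para-dimethoxy pair ((NH4)2Ce(NO3)6, MeCN/H2O, 0 °C) gives 2-heptadecyl-6-methoxycyclohexa-2,5-diene-1,4-dione F9.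
- Reduction (Na2S2O4, THF/H2O, rt) gives 2-heptadecyl-6-methoxybenzene-1,4-diol F10.
- TIPSCl and imidazole can then reach only the hydroxyl flanked by two hydrogens and give 2-heptadecyl-6-methoxy-4-(triisopropylsilyloxy)phenol F11.
- The remaining hindered hydroxyl of F11 is methylated (MeI, K2CO3, DMF, 50 °C) to 11.

Further compounds
F1 | step 6 | (2,3-dimethoxyphenyl)lithium | [Li]c1cccc(OC)c1OC
F2 | step 6 | racemic 1-(2,3-dimethoxyphenyl)heptadecan-1-ol | CCCCCCCCCCCCCCCCC(O)c1cccc(OC)c1OC
F3 | step 6 | 1-heptadecyl-2,3-dimethoxybenzene | CCCCCCCCCCCCCCCCCc1cccc(OC)c1OC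
F4 | step 6 | 2-(3-heptadecyl-4,5-dimethoxyphenyl)-4,4,5,5-tetramethyl-1,3,2-dioxaborolane | CCCCCCCCCCCCCCCCCc1cc(B2OC(C)(C)C(C)(C)O2)cc(OC)c1OC
F5 | step 3 | 2-bromo-3-hydroxy-6-methyl-4H-pyran-4-one | Cc1cc(=O)c(O)c(Br)o1
F6 | step 3 | 2-bromo-3-methoxy-6-methyl-4H-pyran-4-one | Cc1cc(=O)c(OC)c(Br)o1
F7 | step 3 | heptadecylzinc bromide | CCCCCCCCCCCCCCCCC[Zn]Br
F8 | step 7 | 1-heptadecyl-2,3,5-trimethoxybenzene | CCCCCCCCCCCCCCCCCc1cc(OC)cc(OC)c1OC
F9 | step 7 | 2-heptadecyl-6-methoxycyclohexa-2,5-diene-1,4-dione | CCCCCCCCCCCCCCCCCC1=CC(=O)C=C(OC)C1=O
F10 | step 7 | 2-heptadecyl-6-methoxybenzene-1,4-diol | CCCCCCCCCCCCCCCCCc1cc(O)cc(OC)c1O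
F11 | step 7 | 2-heptadecyl-6-methoxy-4-(triisopropylsilyloxy)phenol | CCCCCCCCCCCCCCCCCc1cc(O[Si](C(C)C)(C(C)C)C(C)C)cc(OC)c1O
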